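**Plan**

1. Retrosynthetic cuts, in order: the three O–CH3 bonds; the bond between the benzylic carbon on ring A (the 1,3,5-trisubstituted arene) and the next carbon of the twelve-carbon bridge; the bond between ring B (the 2,6-dioxygenated aryloxy arene) and its first bridge carbon; the diaryl ether C–O bond.
2. Forward: a Chan–Lam coupling makes the diaryl ether, a B-alkyl Suzuki coupling puts an eleven-carbon ester chain on ring B, and reduction then oxidation bring the ring A ester carbon and the chain-end carbon to the aldehyde level.
3. The only ring to be made, the 20-membered macrocycle, then arises in one event: an intramolecular McMurry coupling unites the two formyl carbons, both electrophilic, through titanium-bound ketyl radicals.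
4. Feature that allows this: the bond joins the benzylic carbon of ring A to the first carbon of a bridge of twelve CH2 groups with no other function, so both carbons can be carried as aldehydes (the one on ring A non-enolisable), and the C=C left next to ring A is removed by hydrogenation.
5. Stereochemistry: the target has no stereocentre and no stereogenic double bond; the E/Z mixture from the coupling converges on hydrogenation.

Key step: step 5

Remark: the 20-membered bridge is taken to be long enough that the cyclophane has no stable planar chirality, so no stereocontrol is planned.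

**Route**

Step 1
Reactants: 1 4-bromo-2,6-dimethoxyphenol; 2 [3-methoxy-5-(methoxycarbonyl)phenyl]boronic acid
Product: 3 methyl 3-(4-bromo-2,6-dimethoxyphenoxy)-5-methoxybenzoate
Conditions: Cu(OAc)2 (2 equiv), pyridine (5 equiv), 4 Å MS, CH2Cl2, dry air, rt
Reagents that add atoms: none
Why: Chan–Lam oxidative O-arylation, in which the aryl group of 2 passes to the copper phenoxide of 1 and C–O reductive elimination from trivalent copper follows at room temperature, should tolerate the aryl bromide and is known to accept phenols with two ortho substituents, while the bromine at C-4 of 1 blocks oxidative para coupling of the electron-rich phenol.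

Step 2
Reactants: 3 methyl 3-(4-bromo-2,6-dimethoxyphenoxy)-5-methoxybenzoate; 4 methyl undec-10-enoate
Product: 6 methyl 3-[2,6-dimethoxy-4-(11-methoxy-11-oxoundecyl)phenoxy]-5-methoxybenzoate, via alkylborane 5 (not isolated)
Conditions: 4, 9-BBN, THF, 0 °C to rt; then 3, PdCl2(dppf)·CH2Cl2 (5 mol %), K3PO4 (3 equiv, aq.), DMF, 60 °C
Reagents that add atoms: 9-borabicyclo[3.3.1]nonane (9-BBN), B1C2CCCC1CCC2
Why: Anti-Markovnikov hydroboration of the terminal alkene of 4 by 9-BBN leaves the ester untouched and gives alkylborane 5 (the only compound that keeps the boron and ring carbons of 9-BBN), and the B-alkyl Suzuki–Miyaura coupling of 5 with aryl bromide 3 should form the aryl–CH2 bond, the wide bite angle of dppf favouring reductive elimination over β-hydride elimination.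

Step 3
Reactants: 6 methyl 3-[2,6-dimethoxy-4-(11-methoxy-11-oxoundecyl)phenoxy]-5-methoxybenzoate
Product: 7 11-{4-[3-(hydroxymethyl)-5-methoxyphenoxy]-3,5-dimethoxyphenyl}undecan-1-ol
Conditions: LiAlH4 (2.5 equiv), THF, 0 °C to rt; then H2O
Reagents that add atoms: none
Why: Hydride reduction of esters with LiAlH4 should convert the benzoate and the alkanoate ester alike into primary alcohols, while the aryl methyl ethers and the diaryl ether are inert.

Step 4
Reactants: 7 11-{4-[3-(hydroxymethyl)-5-methoxyphenoxy]-3,5-dimethoxyphenyl}undecan-1-ol
Product: 8 3-[2,6-dimethoxy-4-(11-oxoundecyl)phenoxy]-5-methoxybenzaldehyde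
Conditions: Dess–Martin periodinane (2.6 equiv), CH2Cl2, 0 °C to rt
Reagents that add atoms: none
Why: Dess–Martin oxidation should convert the benzylic and the aliphatic primary alcohol into the aldehydes without over-oxidation under mild conditions, the dialdehyde being used at once in step 5.

Step 5
Reactants: 8 3-[2,6-dimethoxy-4-(11-oxoundecyl)phenoxy]-5-methoxybenzaldehyde
Product: 10 macrocyclic alkene as an E/Z mixture, via titanium pinacolate 9 (not isolated)
Conditions: TiCl3(DME)1.5 (12 equiv), Zn–Cu couple (36 equiv), DME, reflux; 8 added by syringe pump over 30 h, then reflux 6 h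
Reagents that add atoms: titanium trichloride TiCl3 (charged as its DME complex), Cl[Ti](Cl)Cl
Why: Low-valent titanium made from TiCl3(DME)1.5 and Zn–Cu transfers one electron to each carbonyl group, the titanium-bound ketyl radicals of the ring A formyl carbon and of the chain-end formyl carbon combine to the titanium pinacolate 9 (the only compound that holds titanium), and at reflux 9 gives up both oxygen atoms to titanium to leave the C=C of 10. The closest known reaction type is the intramolecular McMurry coupling of dialdehydes to macrocyclic cycloalkenes and stilbene-type cyclophanes. It closes the 20-membered ring (three atoms of the meta-linked ring A, the ether oxygen, four atoms of the para-linked ring B, twelve bridge carbons), formally as a 20-exo-trig attack of the aryl ketyl on the alkanal C=O or as ketyl–ketyl recombination on the metal surface, while the five-membered titanium diolate ring of 9 is only transient. No stereocentre has to be set, since the two carbinol centres of 9 vanish on deoxygenation and the E/Z geometry of 10 is erased in step 6. The step needs ring closure to outrun intermolecular coupling, which slow addition of 8 to a large excess of the reagent should secure (low stationary concentration, both carbonyl groups of one molecule held on the same titanium surface), and it needs chemoselectivity, which 8 provides because apart from the two aldehydes it holds only aryl ethers and an alkyl chain that low-valent titanium leaves alone.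

Step 6
Reactants: 10 macrocyclic alkene as an E/Z mixture
Product: 11 tri-O-methyl ether of the target
Conditions: H2 (1 atm), 10% Pd/C, EtOAc, rt
Reagents that add atoms: none
Why: Heterogeneous catalytic hydrogenation should saturate the 1,2-disubstituted styrene-type double bond of either geometric isomer, while aryl methyl ethers and the diaryl ether are not hydrogenolysed under these conditions.

Step 7
Reactants: 11 tri-O-methyl ether of the target
Product: 12 the target, the 20-membered diaryl ether cyclophane triphenol
Conditions: BBr3 (6 equiv), CH2Cl2, −78 °C to rt; then ice-water (degassed)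
Reagents that add atoms: none
Why: Lewis acid ether cleavage with BBr3 should remove the three methyl groups by complexation at oxygen and SN2 attack of bromide on each methyl carbon, while the diaryl ether, which has no sp3 C–O bond, survives.

**Compound list**

1 | 4-bromo-2,6-dimethoxyphenol | COc1cc(Br)cc(OC)c1O | starting material
2 | [3-methoxy-5-(methoxycarbonyl)phenyl]boronic acid | COC(=O)c1cc(OC)cc(c1)B(O)O | starting material
3 | methyl 3-(4-bromo-2,6-dimethoxyphenoxy)-5-methoxybenzoate | COC(=O)c1cc(OC)cc(c1)Oc1c(OC)cc(Br)cc1OC | intermediate
4 | methyl undec-10-enoate | C=CCCCCCCCCC(=O)OC | starting material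
5 | methyl 11-(9-borabicyclo[3.3.1]nonan-9-yl)undecanoate | COC(=O)CCCCCCCCCCB1C2CCCC1CCC2 | intermediate
6 | methyl 3-[2,6-dimethoxy-4-(11-methoxy-11-oxoundecyl)phenoxy]-5-methoxybenzoate | COC(=O)c1cc(OC)cc(c1)Oc1c(OC)cc(cc1OC)CCCCCCCCCCC(=O)OC | intermediate
7 | 11-{4-[3-(hydroxymethyl)-5-methoxyphenoxy]-3,5-dimethoxyphenyl}undecan-1-ol | COc1cc(CO)cc(c1)Oc1c(OC)cc(cc1OC)CCCCCCCCCCCO | intermediate
8 | 3-[2,6-dimethoxy-4-(11-oxoundecyl)phenoxy]-5-methoxybenzaldehyde | COc1cc(C=O)cc(c1)Oc1c(OC)cc(cc1OC)CCCCCCCCCCC=O | intermediate
9 | macrocyclic titanium pinacolate: the ring-closed 1,2-diol of 8 bound through both oxygens to titanium (further ligands on titanium not drawn; the two carbinol centres are undefined and are destroyed in the same step) | COc1cc2cc(c1)Oc1c(OC)cc(cc1OC)CCCCCCCCCCC1O[Ti]OC21 | intermediate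
10 | macrocyclic alkene, E/Z mixture: 20-membered cyclophane in which ring A (5-methoxy-1,3-phenylene) is joined through O to C-1 of ring B (2,6-dimethoxy-1,4-phenylene) and through CH=CH–(CH2)10 to C-4 of ring B, the CH=CH unit being attached to ring A | COc1cc2cc(c1)Oc1c(OC)cc(cc1OC)CCCCCCCCCCC=C2 | intermediate
11 | tri-O-methyl ether of the target: the same cyclophane with a saturated (CH2)12 bridge | COc1cc2cc(c1)Oc1c(OC)cc(cc1OC)CCCCCCCCCCCC2 | intermediate
12 | target: cyclophane with ring A (5-hydroxy-1,3-phenylene), ether oxygen, ring B (2,6-dihydroxy-1,4-phenylene) and a (CH2)12 bridge; no stereocentre | Oc1cc2cc(c1)Oc1c(O)cc(cc1O)CCCCCCCCCCCC2 | target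

**Count and risks**

Total step count: 7. Longest linear sequence: 7 steps (1 → 3 → 6 → 7 → 8 → 10 → 11 → 12).

Steps most likely to fail:

Step 5. Intermolecular carbonyl coupling may outrun ring closure and give oligomers, or the reaction may stop at the pinacol stage or reduce the aryl aldehyde without coupling. Fallback: the ring would be closed by olefin metathesis, which is reversible and returns oligomers to the ring under dilution. It sets out from 8. Double Wittig methylenation (Ph3PCH3Br, KOtBu, THF, 0 °C) should give the diene 5-(dodec-11-en-1-yl)-2-(3-ethenyl-5-methoxyphenoxy)-1,3-dimethoxybenzene F1. Ring-closing metathesis of F1 (second-generation Grubbs catalyst, RuCl2(=CHPh)(PCy3)(H2IMes), toluene, high dilution, 60 °C) should then give alkene 10 with loss of ethylene, where the route is rejoined.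

Step 1. Transfer of the aryl group to the doubly ortho-substituted phenoxide may be slow, so that protodeboronation and oxidative homocoupling consume the boronic acid, or the electron-rich phenol is oxidised. Fallback: a metal-free arylation with a diaryliodonium salt, which is little affected by ortho substituents on the phenol. It sets out from 1. Purchased methyl 3-iodo-5-methoxybenzoate would be converted in one pot (mCPBA, TsOH·H2O, MeCN, then 1,3,5-trimethoxybenzene) into [3-methoxy-5-(methoxycarbonyl)phenyl](2,4,6-trimethoxyphenyl)iodonium 4-methylbenzenesulfonate F2. Treating 1 with F2 and K2CO3 in toluene at 50 °C should transfer the less electron-rich aryl group (the ester-bearing one; the trimethoxyphenyl group acts as the non-transferred ligand) to oxygen and give 3, where the route is rejoined.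

Step 2. β-Hydride elimination from the alkylpalladium intermediate or protodeboronation of 5 may compete with coupling at the electron-rich, para-oxygenated aryl bromide, and the aqueous base may saponify the esters. Fallback: the chain would be attached through an sp carbon, which has no β-hydrogen. It sets out from 3. Sonogashira coupling with purchased undec-10-yn-1-ol (PdCl2(PPh3)2, CuI, Et3N, DMF, 80 °C) should give methyl 3-[4-(11-hydroxyundec-1-yn-1-yl)-2,6-dimethoxyphenoxy]-5-methoxybenzoate F3. Hydrogenation (H2, 10% Pd/C, EtOAc) should saturate the alkyne to methyl 3-[4-(11-hydroxyundecyl)-2,6-dimethoxyphenoxy]-5-methoxybenzoate F4, and LiAlH4 reduction of the remaining ester should give diol 7, where the route is rejoined.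

**Further compounds**

F1 | step 5 | 5-(dodec-11-en-1-yl)-2-(3-ethenyl-5-methoxyphenoxy)-1,3-dimethoxybenzene | COc1cc(C=C)cc(c1)Oc1c(OC)cc(cc1OC)CCCCCCCCCCC=C
F2 | step 1 | [3-methoxy-5-(methoxycarbonyl)phenyl](2,4,6-trimethoxyphenyl)iodonium 4-methylbenzenesulfonate | COC(=O)c1cc(OC)cc(c1)[I+]c1c(OC)cc(OC)cc1OC.Cc1ccc(cc1)S(=O)(=O)[O-]
F3 | step 2 | methyl 3-[4-(11-hydroxyundec-1-yn-1-yl)-2,6-dimethoxyphenoxy]-5-methoxybenzoate | COC(=O)c1cc(OC)cc(c1)Oc1c(OC)cc(cc1OC)C#CCCCCCCCCCO
F4 | step 2 | methyl 3-[4-(11-hydroxyundecyl)-2,6-dimethoxyphenoxy]-5-methoxybenzoate | COC(=O)c1cc(OC)cc(c1)Oc1c(OC)cc(cc1OC)CCCCCCCCCCCO
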